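**Retrosynthetic overview**
1. The target is (+)-pinoresinol joined C5–C5' to (2R,3R)-taxifolin. The last disconnections are hydrogenolytic deprotection and the biaryl bond, made by borylation/Suzuki–Miyaura coupling of a flavanonol aryl triflate with 5-iodo-(+)-pinoresinol.
2. Flavanonol half: rings A, C and B and both stereocentres are bought as (2R,3R)-dihydromyricetin. Its third B-ring oxygen (5'-OH) becomes the triflate (3',4'-OH as Ph2C ketal, 7-OH as benzyl ether), so the biaryl C–C bond replaces a C–O bond.
3. Lignan half: 5-iodo-(+)-pinoresinol ⇒ (+)-pinoresinol ⇒ (−)-secoisolariciresinol by a double dehydrogenative cyclisation through two p-quinone methides. Both tetrahydrofuran rings close in one operation and C7/C7' are set from C8/C8'.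
4. (−)-Secoisolariciresinol ⇒ LiAlH4 reduction of the (R,R)-dimer from oxidative enolate homocoupling of the Evans imide of dihydroferulic acid (sets C8/C8').
5. Ring order: the flavanonol rings are present from the start; the two furofuran rings form together in step 4; no ring is formed afterwards.

Assumption: commercial (+)-dihydromyricetin (ampelopsin) is the (2R,3R) enantiomer, and the target is read as (7S,7'S,8R,8'R)-pinoresinol linked C5–C5' to (2R,3R)-taxifolin.

**Step 1**
Reactants: 1 3-(4-hydroxy-3-methoxyphenyl)propanoic acid (dihydroferulic acid); 2 (S)-4-isopropyloxazolidin-2-one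
Product: 4 (4S)-4-isopropyl-3-[3-(3-methoxy-4-pivaloyloxyphenyl)propanoyl]oxazolidin-2-one, via mixed pivalic anhydride 3 (not isolated)
Conditions: PivCl (2.4 equiv), Et3N, DMAP (cat.), THF, −10 °C; then 2, LiCl, rt
Reagents that add atoms: pivaloyl chloride, CC(C)(C)C(=O)Cl
Why: Excess pivaloyl chloride esterifies the phenol and turns the acid into the mixed pivalic anhydride, whose unhindered carbonyl is then attacked by the LiCl-activated oxazolidinone (mixed-anhydride N-acylation of an Evans auxiliary); no new stereocentre is formed.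

**Step 2**
Reactants: 4 (two molecules)
Product: 6 (2R,3R)-2,3-bis(3-methoxy-4-pivaloyloxybenzyl)succinic bis-imide of (S)-4-isopropyloxazolidin-2-one, via lithium Z-enolate 5 (not isolated)
Conditions: LDA (1.1 equiv), THF, −78 °C; then PhI(OAc)2 (0.55 equiv), −78 → −20 °C
Reagents that add atoms: none
Why: Oxidative enolate homocoupling of the chelated Evans Z-enolate with a hypervalent iodine oxidant: each new C–C bond forms on the enolate face anti to the isopropyl group, so the (S)-auxiliary gives the C2-symmetric (R,R)-dimer that fixes C8 and C8', and the hindered aryl pivalates tolerate LDA at −78 °C.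

**Step 3**
Reactants: 6 (R,R)-bis-imide
Product: 7 (−)-secoisolariciresinol, (2R,3R)-2,3-bis(4-hydroxy-3-methoxybenzyl)butane-1,4-diol
Conditions: LiAlH4 (6 equiv), THF, 0 °C → rt; aq potassium sodium tartrate work-up
Reagents that add atoms: none
Why: Hydride reduction cleaves both N-acyl oxazolidinones to primary alcohols and both aryl pivalates to phenols in one operation, and the two stereocentres are not epimerisable under these conditions and keep the R,R configuration.

**Step 4**
Reactants: 7 (−)-secoisolariciresinol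
Product: 11 (+)-pinoresinol, via seco quinone methide 8 (not isolated), via (+)-lariciresinol 9 (not isolated), via lariciresinol quinone methide 10 (not isolated)
Conditions: DDQ (2.05 equiv, portionwise), anhydrous 1,4-dioxane (0.02 M), 15 °C → rt
Reagents that add atoms: none
Why: Proposed new method: DDQ dehydrogenates each 4-alkylguaiacol unit to a p-quinone methide that is trapped 5-exo by the CH2OH on the neighbouring carbon (intramolecular oxa-1,6-addition), the first closure placing the aryl trans to the C8 substituent (lariciresinol) and the second closing the necessarily cis-fused ring with its aryl on the convex face, so the fixed (8R,8'R) centres dictate (7S,7'S); the closest known reactions are DDQ oxidation of 4-alkylphenols to quinone methides with alcohol trapping and the quinone-methide ring closures in oxidative coniferyl alcohol dimerisation.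

**Step 5**
Reactants: 11 (+)-pinoresinol
Product: 12 5-iodo-(+)-pinoresinol
Conditions: I2 (0.8 equiv), NaHCO3, THF–H2O, 0 °C
Reagents that add atoms: iodine, II
Why: Electrophilic aromatic iodination of the phenolate goes to C5, the only free position ortho to the activating oxygen, and sub-stoichiometric iodine favours the mono-iodide (unreacted 11 is recovered and recycled); no stereocentre is touched.

**Step 6**
Reactants: 13 (2R,3R)-dihydromyricetin
Product: 14 3',4'-O-(diphenylmethylene)dihydromyricetin
Conditions: Ph2CCl2 (1.3 equiv), Ph2O, 160 °C, N2, 30 min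
Reagents that add atoms: dichlorodiphenylmethane, ClC(Cl)(c1ccccc1)c1ccccc1
Why: Ketalisation of a vicinal phenolic diol: dichlorodiphenylmethane bridges two adjacent hydroxyls of the symmetric pyrogallol ring B and leaves exactly one B-ring hydroxyl (5'-OH) free, while the base-free conditions leave C2 and C3 untouched.

**Step 7**
Reactants: 14 3',4'-O-(diphenylmethylene)dihydromyricetin
Product: 15 7-O-benzyl-3',4'-O-(diphenylmethylene)dihydromyricetin
Conditions: BnBr (1.05 equiv), K2CO3 (1.1 equiv), DMF, 0 °C → rt
Reagents that add atoms: benzyl bromide, BrCc1ccccc1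
Why: Williamson etherification is selective for the 7-OH, which as a vinylogous acid is far more acidic than the 5'-OH, the hydrogen-bonded 5-OH and the 3-OH; with the 4'-oxygen ketalised the base-induced ring opening that would epimerise C2 is blocked.

**Step 8**
Reactants: 15 7-O-benzyl-3',4'-O-(diphenylmethylene)dihydromyricetin
Product: 16 7-O-benzyl-3',4'-O-(diphenylmethylene)dihydromyricetin 5'-O-triflate
Conditions: PhNTf2 (1.1 equiv), Et3N, DMAP (cat.), CH2Cl2, 0 °C → rt
Reagents that add atoms: N-phenylbis(trifluoromethanesulfonimide), FC(F)(F)S(=O)(=O)N(c1ccccc1)S(=O)(=O)C(F)(F)F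
Why: Phenol triflation with the mild triflyl donor reacts only at the unchelated 5'-phenol (the chelated 5-OH and the secondary 3-OH stay free), turning the surplus oxygen of dihydromyricetin into the handle for the biaryl bond.

**Step 9**
Reactants: 16 aryl triflate; 12 5-iodo-(+)-pinoresinol
Product: 18 7-O-benzyl-3',4'-O-(diphenylmethylene) derivative of the target, via arylboronic pinacol ester 17 (not isolated)
Conditions: B2pin2 (1.05 equiv), Pd(dppf)Cl2 (5 mol %), KOAc, 1,4-dioxane, 80 °C; then 12, aq K3PO4, 60 °C, degassed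
Reagents that add atoms: none
Why: One-pot Miyaura borylation of the aryl triflate followed by Suzuki–Miyaura coupling with the ortho-iodophenol (free phenols are tolerated, as with 5-iodovanillin) forms the C5–C5' bond without involving any stereocentre, and the degassed, mildly basic medium spares the dihydroflavonol.

**Step 10**
Reactants: 18 protected biaryl
Product: 19 CNP0226398.1 (target)
Conditions: H2 (1 atm), 10% Pd/C, EtOAc–MeOH, rt, monitored
Reagents that add atoms: none
Why: Catalytic hydrogenolysis removes the benzyl ether and the doubly benzylic diphenylmethylene ketal faster than it attacks the hindered furofuran benzylic ethers, the aryl methyl ethers or the chelated ketone, and no stereocentre is affected.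

**Compound list**
1 | 3-(4-hydroxy-3-methoxyphenyl)propanoic acid (dihydroferulic acid) | COc1cc(CCC(=O)O)ccc1O | starting material
2 | (S)-4-isopropyloxazolidin-2-one | CC(C)[C@H]1COC(=O)N1 | starting material
3 | 3-(3-methoxy-4-pivaloyloxyphenyl)propanoic pivalic anhydride (formed in the flask) | COc1cc(CCC(=O)OC(=O)C(C)(C)C)ccc1OC(=O)C(C)(C)C | intermediate
4 | (4S)-4-isopropyl-3-[3-(3-methoxy-4-pivaloyloxyphenyl)propanoyl]oxazolidin-2-one | CC(C)[C@H]1COC(=O)N1C(=O)CCc1ccc(OC(=O)C(C)(C)C)c(OC)c1 | intermediate
5 | lithium Z-enolate of 4 (formed in the flask) | CC(C)[C@H]1COC(=O)N1/C(O[Li])=C/Cc1ccc(OC(=O)C(C)(C)C)c(OC)c1 | intermediate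
6 | (2R,3R)-2,3-bis(3-methoxy-4-pivaloyloxybenzyl)succinic bis-imide of (S)-4-isopropyloxazolidin-2-one | CC(C)[C@H]1COC(=O)N1C(=O)[C@H](Cc1ccc(OC(=O)C(C)(C)C)c(OC)c1)[C@@H](Cc1ccc(OC(=O)C(C)(C)C)c(OC)c1)C(=O)N1C(=O)OC[C@@H]1C(C)C | intermediate
7 | (−)-secoisolariciresinol, (2R,3R)-2,3-bis(4-hydroxy-3-methoxybenzyl)butane-1,4-diol | OC[C@H](Cc1ccc(O)c(OC)c1)[C@H](CO)Cc1ccc(O)c(OC)c1 | intermediate
8 | mono-p-quinone methide of 7 (C7=C1, E/Z mixture, formed in the flask) | COC1=CC(=C[C@@H](CO)[C@H](CO)Cc2ccc(O)c(OC)c2)C=CC1=O | intermediate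
9 | (+)-lariciresinol (7S,8R,8'R) (formed in the flask) | COc1cc([C@H]2OC[C@H](Cc3ccc(O)c(OC)c3)[C@@H]2CO)ccc1O | intermediate
10 | p-quinone methide of 9 at C7' (E/Z mixture, formed in the flask) | COc1cc([C@H]2OC[C@H](C=C3C=CC(=O)C(OC)=C3)[C@@H]2CO)ccc1O | intermediate
11 | (+)-pinoresinol (7S,7'S,8R,8'R) | COc1cc([C@H]2OC[C@H]3[C@@H]2CO[C@@H]3c2ccc(O)c(OC)c2)ccc1O | intermediate
12 | 5-iodo-(+)-pinoresinol (iodine ortho to one phenolic OH) | COc1cc([C@H]2OC[C@H]3[C@@H]2CO[C@@H]3c2cc(OC)c(O)c(I)c2)ccc1O | intermediate
13 | (2R,3R)-dihydromyricetin (ampelopsin) | Oc1cc(cc(O)c1O)[C@H]1Oc2cc(O)cc(O)c2C(=O)[C@@H]1O | starting material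
14 | 3',4'-O-(diphenylmethylene)dihydromyricetin (5'-OH free) | Oc1cc(cc2OC(c3ccccc3)(c3ccccc3)Oc12)[C@H]1Oc2cc(O)cc(O)c2C(=O)[C@@H]1O | intermediate
15 | 7-O-benzyl-3',4'-O-(diphenylmethylene)dihydromyricetin | Oc1cc(cc2OC(c3ccccc3)(c3ccccc3)Oc12)[C@H]1Oc2cc(OCc3ccccc3)cc(O)c2C(=O)[C@@H]1O | intermediate
16 | 7-O-benzyl-3',4'-O-(diphenylmethylene)dihydromyricetin 5'-O-triflate | O=S(=O)(Oc1cc(cc2OC(c3ccccc3)(c3ccccc3)Oc12)[C@H]1Oc2cc(OCc3ccccc3)cc(O)c2C(=O)[C@@H]1O)C(F)(F)F | intermediate
17 | 5'-pinacolboronate corresponding to 16 (Bpin in place of OTf, formed in the flask) | CC1(C)OB(OC1(C)C)c1cc(cc2OC(c3ccccc3)(c3ccccc3)Oc12)[C@H]1Oc2cc(OCc3ccccc3)cc(O)c2C(=O)[C@@H]1O | intermediate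
18 | target carrying 7-O-benzyl and 3',4'-O-diphenylmethylene groups on the flavanonol | COc1cc([C@H]2OC[C@H]3[C@@H]2CO[C@@H]3c2cc(OC)c(O)c(-c3cc([C@H]4Oc5cc(OCc6ccccc6)cc(O)c5C(=O)[C@@H]4O)cc4OC(c5ccccc5)(c5ccccc5)Oc34)c2)ccc1O | intermediate
19 | CNP0226398.1: (2R,3R)-taxifolin joined at C5' to C5 of (+)-pinoresinol | COc1cc([C@H]2OC[C@H]3[C@@H]2CO[C@@H]3c2cc(OC)c(O)c(-c3cc([C@H]4Oc5cc(O)cc(O)c5C(=O)[C@@H]4O)cc(O)c3O)c2)ccc1O | target

**Totals and risks**
Total step count: 10. Longest linear sequence: 7 steps (steps 1, 2, 3, 4, 5, 9, 10).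

Most likely to fail, first: step 4. DDQ may over-oxidise the new benzylic ethers or the quinone methide may close onto the other arene to give an aryltetralin. The fallback sets out from 7. Peracetylation (Ac2O, pyridine) gives (−)-secoisolariciresinol tetraacetate F1. Radical bromination of both benzylic positions (NBS, AIBN, PhCF3, 80 °C) gives the 7,7'-dibromide F2, whose C7 epimers do not matter. K2CO3 in MeOH–THF at 0 °C then removes the acetates, and each phenoxide expels bromide by 1,6-elimination. This generates the same quinone methides without an oxidant, they are trapped by the freed CH2OH groups, and the route is rejoined at 11.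

Second: step 9. The dihydroflavonol with free 3-OH and 5-OH may epimerise or ring-open under the basic borylation/Suzuki sequence, and the ortho-alkoxy boronate may protodeboronate. The fallback sets out from 16. Stannylation (Me3SnSnMe3, Pd(PPh3)4, LiCl, 1,4-dioxane, 90 °C) gives the aryltrimethylstannane F5. A base-free Stille coupling of F5 with 12 (Pd(PPh3)4, CuI cat., DMF, 60 °C) comes back to the route at 18.

Third: step 5. The mono-iodination is statistical and may give too little 12. The fallback sets out from 11. Exhaustive iodination (I2 2.5 equiv, NaHCO3, THF–H2O) gives 5,5'-diiodo-(+)-pinoresinol F3 as a single product. F3 is used in excess (3 equiv, surplus recovered) in the coupling with boronate 17, made from 16 as in step 9, to give the mono-coupled aryl iodide F4. Hydrogenolysis of F4 (H2, 10% Pd/C, Et3N, EtOAc–MeOH) removes the residual iodine together with the benzyl and diphenylmethylene groups and comes back to the route at 19.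

**Further compounds**
F1 | step 4 | (−)-secoisolariciresinol tetraacetate | CC(=O)OC[C@H](Cc1ccc(OC(C)=O)c(OC)c1)[C@H](COC(C)=O)Cc1ccc(OC(C)=O)c(OC)c1
F2 | step 4 | 7,7'-dibromo-(−)-secoisolariciresinol tetraacetate (C7/C7' epimer mixture) | CC(=O)OC[C@H](C(Br)c1ccc(OC(C)=O)c(OC)c1)[C@H](COC(C)=O)C(Br)c1ccc(OC(C)=O)c(OC)c1
F3 | step 5 | 5,5'-diiodo-(+)-pinoresinol | COc1cc([C@H]2OC[C@H]3[C@@H]2CO[C@@H]3c2cc(OC)c(O)c(I)c2)cc(I)c1O
F4 | step 5 | 5-iodo analogue of 18 (iodine ortho to the phenolic OH of the second guaiacyl ring) | COc1cc([C@H]2OC[C@H]3[C@@H]2CO[C@@H]3c2cc(OC)c(O)c(-c3cc([C@H]4Oc5cc(OCc6ccccc6)cc(O)c5C(=O)[C@@H]4O)cc4OC(c5ccccc5)(c5ccccc5)Oc34)c2)cc(I)c1O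
F5 | step 9 | 5'-trimethylstannyl analogue of 16 (SnMe3 in place of OTf) | C[Sn](C)(C)c1cc(cc2OC(c3ccccc3)(c3ccccc3)Oc12)[C@H]1Oc2cc(OCc3ccccc3)cc(O)c2C(=O)[C@@H]1O
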